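A direct plan would make the achiral α-aryloxy ketone A1, 1-[4-(benzyloxy)-3,5-dimethoxyphenyl]-2-[4-(3-hydroxypropyl)-2-methoxyphenoxy]ethan-1-one, by a Williamson ether synthesis, would add C3 by a catalytic enantioselective hydroxymethylation of A1 under chiral phase-transfer conditions, and would end with hydrogenolysis of the benzyl ether. Its weakest steps would be:
- The enantioselective hydroxymethylation of A1: face selection on an acyclic α-aryloxy ketone enolate by a chiral ion pair has no close precedent, and the product keeps an acidic C2–H next to the ketone in the basic medium that made it, so racemisation, retro-aldol cleavage, loss of water and a second hydroxymethylation would all compete.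
- The same step as the only source of chirality: with a single stereocentre there would be no diastereomer to remove, so a moderate ee could not be upgraded short of chiral chromatography.
- The final hydrogenolysis: it would be run on the finished α-aryloxy aryl ketone, whose C2–O bond and carbonyl group are themselves reducible on palladium, and it would expose the labile C2 centre once more in the last step.

**Retrosynthetic overview**

Target numbering: C1 is the ketone carbon on ring A (4-hydroxy-3,5-dimethoxyphenyl), C2 the stereocentre carrying the O–aryl bond to ring B (2-methoxy-4-(3-hydroxypropyl)phenyl), C3 the CH2OH carbon.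
Key disconnection: C1=O of 12 is traced back to a C1 carbinol and C3 to an ethyl ester, so 12 derives from syn hydroxy ester 8, and 8 from the racemic α-aryloxy β-keto ester 7 by a dynamic kinetic resolution that forms the C1–H bond and sets C1 and C2 together. C2–H in 7 lies between the C1 ketone and the C3 ester and racemises freely, so the lability of C2 becomes the control element.
Keto ester 7 would come from chloride 5 and phenol 6 (C2–O bond), 5 from β-keto ester 4, and 4 from acid 1 by a decarboxylative Claisen condensation (C1–C2 bond). No ring is formed; both benzene rings are bought.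
C2 would thus be fixed by funnelling a racemate, not by face selection on a ketone enolate, could be upgraded by removing the minor diastereomer, and would stay non-enolisable until the last step. The benzyl ether would be hydrogenolysed at the diol stage, and the α-aryloxy ketone would appear only in the final, neutral oxidation that erases the auxiliary C1 centre.

Key step: step 4

Remark: the syn preference and the sense of induction in step 4 are assigned by analogy with α-alkoxy β-aryl β-keto esters; the relative configuration of 8 would be confirmed before it is carried on.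

**Route**

Step 1
Reactants: 1 4-(benzyloxy)-3,5-dimethoxybenzoic acid
Product: 4 ethyl 3-[4-(benzyloxy)-3,5-dimethoxyphenyl]-3-oxopropanoate, via acyl imidazolide 2 (not isolated), via acylmalonic half-ester 3 (not isolated)
Conditions: CDI (1.1 equiv), THF, rt, 2 h; then KO2CCH2CO2Et (1.5 equiv), MgCl2 (1.5 equiv), Et3N (2.5 equiv), THF/MeCN, rt to 45 °C, 12 h; 1 M HCl work-up
Reagents that add atoms: potassium ethyl malonate, [K+].[O-]C(=O)CC(=O)OCC
Why: Masamune–Brooks decarboxylative Claisen condensation, in which the magnesium enolate of the malonate half-ester is C-acylated by the aroyl imidazolide and the acylmalonate loses CO2 on acidic work-up, forming the C1–C2 bond under conditions that leave the benzyl and methyl ethers untouched.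

Step 2
Reactants: 4 ethyl 3-[4-(benzyloxy)-3,5-dimethoxyphenyl]-3-oxopropanoate
Product: 5 ethyl 3-[4-(benzyloxy)-3,5-dimethoxyphenyl]-2-chloro-3-oxopropanoate (racemic)
Conditions: SO2Cl2 (1.05 equiv), CH2Cl2, 0 °C to rt, 2 h
Reagents that add atoms: sulfuryl chloride, ClS(Cl)(=O)=O
Why: α-Chlorination of the β-keto ester through its enol, which should stop at the monochloride with one equivalent because the product enolises less readily, while the aroyl group deactivates ring A toward electrophilic chlorination.

Step 3
Reactants: 5 ethyl 3-[4-(benzyloxy)-3,5-dimethoxyphenyl]-2-chloro-3-oxopropanoate; 6 dihydroconiferyl alcohol, 4-(3-hydroxypropyl)-2-methoxyphenol (1.05 equiv)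
Product: 7 ethyl 3-[4-(benzyloxy)-3,5-dimethoxyphenyl]-2-[4-(3-hydroxypropyl)-2-methoxyphenoxy]-3-oxopropanoate (racemic)
Conditions: K2CO3 (2.0 equiv), acetone, rt to 45 °C, 8–12 h; dilute acid work-up
Reagents that add atoms: none
Why: Williamson-type SN2 displacement of the doubly activated chloride by the phenoxide, K2CO3 ionising the phenol (pKa about 10) but not the primary alcohol (pKa about 16), so the C2–O bond forms without protection of the side chain and deliberately as a racemate, since C2 is set in step 4.

Step 4
Reactants: 7 ethyl 3-[4-(benzyloxy)-3,5-dimethoxyphenyl]-2-[4-(3-hydroxypropyl)-2-methoxyphenoxy]-3-oxopropanoate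
Product: 8 ethyl (2R,3S)-3-[4-(benzyloxy)-3,5-dimethoxyphenyl]-3-hydroxy-2-[4-(3-hydroxypropyl)-2-methoxyphenoxy]propanoate
Conditions: RuCl[(R,R)-TsDPEN](p-cymene) (1–2 mol %), HCO2H/Et3N 5:2 (5 equiv HCO2H), CH2Cl2, 30 °C, 24–48 h; purification to a single diastereomer by chromatography or crystallisation
Reagents that add atoms: none
Why: Noyori–Ikariya asymmetric transfer hydrogenation run as a dynamic kinetic resolution: the Ru–H/N–H pair formed from formate delivers hydride and proton to the C1 ketone through the six-membered outer-sphere transition state, while HCO2H/Et3N interconverts the two enantiomers of 7 through the enol of the β-keto ester, C2–H being flanked by the C1 ketone and the C3 ester and further acidified by the aryloxy group (pKa about 10). The closest known reaction type is the transfer-hydrogenative DKR of α-alkoxy β-aryl β-keto esters, which gives syn α-alkoxy β-hydroxy esters with high diastereo- and enantioselectivity. No ring is closed. The C1 carbinol is set by the catalyst through the CH–π contact between ring A and the η6-arene, the (R,R)-ligand giving the 3S carbinol (the descriptor is inverted relative to 1-phenylethanol because the C2 branch outranks the aryl group), and C2 is set by the substrate, the (2R)-enantiomer being reduced faster in a Felkin-type arrangement that leads to the syn isomer, so the whole racemate should be funnelled into (2R,3S)-8. The step needs ketone-over-ester chemoselectivity (inherent to this catalyst), racemisation faster than reduction (secured by the doubly activated C2–H) and a high syn preference, because the anti isomer would carry the wrong C2 configuration into the target; 8 would therefore be brought to diastereomeric purity here, and any O-formylation of the primary hydroxyl would be undone by the hydride of step 5.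

Step 5
Reactants: 8 ethyl (2R,3S)-3-[4-(benzyloxy)-3,5-dimethoxyphenyl]-3-hydroxy-2-[4-(3-hydroxypropyl)-2-methoxyphenoxy]propanoate
Product: 10 (1S,2S)-1-[4-(benzyloxy)-3,5-dimethoxyphenyl]-2-[4-(3-hydroxypropyl)-2-methoxyphenoxy]propane-1,3-diol, via aldehyde 9 (not isolated)
Conditions: LiBH4 (3 equiv), THF, 0 °C to rt, 4 h; sat. NH4Cl
Reagents that add atoms: none
Why: Borohydride reduction of the α-aryloxy-activated ester to the C3 primary alcohol, in which the weakly basic hydride should not epimerise C2 and the transient aldehyde is reduced faster than it enolises; C2 keeps its spatial arrangement and changes descriptor from R to S only because CH2OH now ranks below the carbinol carbon.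

Step 6
Reactants: 10 (1S,2S)-1-[4-(benzyloxy)-3,5-dimethoxyphenyl]-2-[4-(3-hydroxypropyl)-2-methoxyphenoxy]propane-1,3-diol
Product: 11 (1S,2S)-1-(4-hydroxy-3,5-dimethoxyphenyl)-2-[4-(3-hydroxypropyl)-2-methoxyphenoxy]propane-1,3-diol
Conditions: H2 (1 atm), 10% Pd/C, EtOAc/EtOH 4:1, rt, 2–4 h
Reagents that add atoms: none
Why: Catalytic hydrogenolysis of the benzyl aryl ether at the diol oxidation level, where no ketone is present, neither stereocentre is enolisable and the secondary benzylic hydroxyl, without acid, should be retained at 1 atm and rt.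

Step 7
Reactants: 11 (1S,2S)-1-(4-hydroxy-3,5-dimethoxyphenyl)-2-[4-(3-hydroxypropyl)-2-methoxyphenoxy]propane-1,3-diol
Product: 12 (S)-3-hydroxy-1-(4-hydroxy-3,5-dimethoxyphenyl)-2-[4-(3-hydroxypropyl)-2-methoxyphenoxy]propan-1-one (target)
Conditions: DDQ (1.1 equiv), 1,4-dioxane, rt, 1–2 h; filtration of the hydroquinone, chromatography below 30 °C
Reagents that add atoms: none
Why: Chemoselective DDQ dehydrogenation of the 4-hydroxybenzylic secondary alcohol (hydride abstraction assisted by the para phenol, through the hydroxy quinone methide tautomer of the ketone), which should leave both primary alcohols and the less electron-rich benzylic CH2 of ring B alone; the medium is neutral, so C2 keeps its S configuration while the auxiliary C1 centre is erased.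

**Compound list**

1 | 4-(benzyloxy)-3,5-dimethoxybenzoic acid | OC(=O)c1cc(OC)c(OCc2ccccc2)c(OC)c1 | starting material
2 | [4-(benzyloxy)-3,5-dimethoxyphenyl](1H-imidazol-1-yl)methanone (acyl imidazolide, not isolated) | O=C(c1cc(OC)c(OCc2ccccc2)c(OC)c1)n1ccnc1 | intermediate
3 | 2-[4-(benzyloxy)-3,5-dimethoxybenzoyl]-3-ethoxy-3-oxopropanoic acid (acylmalonic half-ester, present as its magnesium chelate, not isolated) | CCOC(=O)C(C(=O)O)C(=O)c1cc(OC)c(OCc2ccccc2)c(OC)c1 | intermediate
4 | ethyl 3-[4-(benzyloxy)-3,5-dimethoxyphenyl]-3-oxopropanoate | CCOC(=O)CC(=O)c1cc(OC)c(OCc2ccccc2)c(OC)c1 | intermediate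
5 | ethyl 3-[4-(benzyloxy)-3,5-dimethoxyphenyl]-2-chloro-3-oxopropanoate (racemic) | CCOC(=O)C(Cl)C(=O)c1cc(OC)c(OCc2ccccc2)c(OC)c1 | intermediate
6 | dihydroconiferyl alcohol, 4-(3-hydroxypropyl)-2-methoxyphenol | COc1cc(CCCO)ccc1O | starting material
7 | ethyl 3-[4-(benzyloxy)-3,5-dimethoxyphenyl]-2-[4-(3-hydroxypropyl)-2-methoxyphenoxy]-3-oxopropanoate (racemic) | COc1cc(CCCO)ccc1OC(C(=O)OCC)C(=O)c1cc(OC)c(OCc2ccccc2)c(OC)c1 | intermediate
8 | ethyl (2R,3S)-3-[4-(benzyloxy)-3,5-dimethoxyphenyl]-3-hydroxy-2-[4-(3-hydroxypropyl)-2-methoxyphenoxy]propanoate | COc1cc(CCCO)ccc1O[C@@H](C(=O)OCC)[C@@H](O)c1cc(OC)c(OCc2ccccc2)c(OC)c1 | intermediate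
9 | (2R,3S)-3-[4-(benzyloxy)-3,5-dimethoxyphenyl]-3-hydroxy-2-[4-(3-hydroxypropyl)-2-methoxyphenoxy]propanal (not isolated) | COc1cc(CCCO)ccc1O[C@@H](C=O)[C@@H](O)c1cc(OC)c(OCc2ccccc2)c(OC)c1 | intermediate
10 | (1S,2S)-1-[4-(benzyloxy)-3,5-dimethoxyphenyl]-2-[4-(3-hydroxypropyl)-2-methoxyphenoxy]propane-1,3-diol | COc1cc(CCCO)ccc1O[C@@H](CO)[C@@H](O)c1cc(OC)c(OCc2ccccc2)c(OC)c1 | intermediate
11 | (1S,2S)-1-(4-hydroxy-3,5-dimethoxyphenyl)-2-[4-(3-hydroxypropyl)-2-methoxyphenoxy]propane-1,3-diol | COc1cc(CCCO)ccc1O[C@@H](CO)[C@@H](O)c1cc(OC)c(O)c(OC)c1 | intermediate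
12 | (S)-3-hydroxy-1-(4-hydroxy-3,5-dimethoxyphenyl)-2-[4-(3-hydroxypropyl)-2-methoxyphenoxy]propan-1-one | COc1cc(CCCO)ccc1O[C@@H](CO)C(=O)c1cc(OC)c(O)c(OC)c1 | target

**Step count and risks**

Total step count: 7. Longest linear sequence: 7 steps (1 to 12); phenol 6 is bought and enters in step 3.

Steps most likely to fail:

1. Step 4 (key step). What may go wrong: incomplete diastereocontrol, or slow hydride transfer to the bulky α-aryloxy keto ester, which after erasure of C1 would show up as erosion of ee at C2. The fallback sets out from 6 and comes back at 10, and moves the stereo-determining event to a C1–C2 bond formation under auxiliary control. Phenol 6 would be alkylated (K2CO3, NaI, acetone) with (R)-4-benzyl-3-(2-chloroacetyl)oxazolidin-2-one F1 to give the aryloxyacetyl imide F2. Its (Z)-boron enolate (Bu2BOTf 2.2 equiv, iPr2NEt, CH2Cl2, −78 to 0 °C, the extra equivalent being taken up by the primary hydroxyl and released in the oxidative work-up) would add to 4-(benzyloxy)-3,5-dimethoxybenzaldehyde F3 in an Evans syn glycolate aldol reaction to give the syn aldol adduct F4. Reductive removal of the auxiliary with LiBH4 (THF, 0 °C) would then give diol 10 directly.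

2. Step 7. What may go wrong: oxidative degradation of the free syringyl phenol (quinone formation with loss of the side chain, phenol coupling) in competition with the benzylic dehydrogenation, or epimerisation at C2 during isolation. The fallback sets out from 10 and comes back at 12, reversing the order of unmasking and oxidation. The still benzylated diol 10 would be oxidised at the secondary benzylic alcohol by nitroxyl-catalysed aerobic oxidation (4-acetamido-TEMPO 5 mol %, HNO3 and HCl 10 mol % each, O2, MeCN/H2O, 45 °C) to the benzyl-protected (S)-ketone F5. The benzyl ether would then be cleaved without hydrogen by BCl3 with pentamethylbenzene as cation scavenger (CH2Cl2, −78 °C) to give 12.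

3. Step 3. What may go wrong: attack of the phenoxide at chlorine instead of carbon (chlorine transfer to the phenol with reduction of 5 back to 4), or deprotonation of 5 to an unreactive enolate, so that the substitution stalls. The fallback sets out from 6, uses acyl imidazolide 2 made from 1 as in step 1, and comes back at 7; the last bond made would be C1–C2 instead of C2–O. Phenol 6 would be alkylated (K2CO3, acetone, 50 °C) with diethyl 2-chloromalonate F6 to the diethyl aryloxymalonate F7. One ester would be saponified (KOH 1.0 equiv, EtOH, rt) to the potassium half-ester salt F8. F8 would then be C-acylated by 2 under the Masamune–Brooks conditions (MgCl2, Et3N, THF/MeCN) and would give 7 after decarboxylation on acidic work-up.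

**Further compounds**

F1 | step 4 | (R)-4-benzyl-3-(2-chloroacetyl)oxazolidin-2-one | O=C1OC[C@@H](Cc2ccccc2)N1C(=O)CCl
F2 | step 4 | (R)-4-benzyl-3-{2-[4-(3-hydroxypropyl)-2-methoxyphenoxy]acetyl}oxazolidin-2-one | COc1cc(CCCO)ccc1OCC(=O)N1[C@H](Cc2ccccc2)COC1=O
F3 | step 4 | 4-(benzyloxy)-3,5-dimethoxybenzaldehyde | COc1cc(C=O)cc(OC)c1OCc1ccccc1
F4 | step 4 | (R)-4-benzyl-3-{(2R,3S)-3-[4-(benzyloxy)-3,5-dimethoxyphenyl]-3-hydroxy-2-[4-(3-hydroxypropyl)-2-methoxyphenoxy]propanoyl}oxazolidin-2-one | COc1cc(CCCO)ccc1O[C@@H](C(=O)N1[C@H](Cc2ccccc2)COC1=O)[C@@H](O)c1cc(OC)c(OCc2ccccc2)c(OC)c1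
F5 | step 7 | (S)-1-[4-(benzyloxy)-3,5-dimethoxyphenyl]-3-hydroxy-2-[4-(3-hydroxypropyl)-2-methoxyphenoxy]propan-1-one | COc1cc(CCCO)ccc1O[C@@H](CO)C(=O)c1cc(OC)c(OCc2ccccc2)c(OC)c1
F6 | step 3 | diethyl 2-chloromalonate | CCOC(=O)C(Cl)C(=O)OCC
F7 | step 3 | diethyl 2-[4-(3-hydroxypropyl)-2-methoxyphenoxy]malonate | CCOC(=O)C(Oc1ccc(CCCO)cc1OC)C(=O)OCC
F8 | step 3 | potassium 3-ethoxy-2-[4-(3-hydroxypropyl)-2-methoxyphenoxy]-3-oxopropanoate | [K+].[O-]C(=O)C(Oc1ccc(CCCO)cc1OC)C(=O)OCC
A1 | direct plan | 1-[4-(benzyloxy)-3,5-dimethoxyphenyl]-2-[4-(3-hydroxypropyl)-2-methoxyphenoxy]ethan-1-one | COc1cc(CCCO)ccc1OCC(=O)c1cc(OC)c(OCc2ccccc2)c(OC)c1
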